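Locants follow germacrane numbering throughout: ring carbons C1–C10 (C1=C10 alkene), C11 (butenolide α-carbon), C12 (lactone carbonyl), C13 (acetoxymethyl carbon), C14 (formyl carbon on C10), C15 (methyl on C4). Compound numbers are those of the steps and the compound list.

## Analysis of the target

Target 47 is a germacranolide: a ten-membered carbocycle (C1–C10) fused through C6 and C7 to a butenolide (O–C12(=O)–C11=C7). The C1=C10 alkene carries the formyl carbon C14 and has the ring carbons C9 and C2 cis, so it is E by the sequence rule but cis within the ring. C4 and C5 form a trans-epoxide with the C15 methyl on C4. C8 bears an isovalerate and C11 bears the acetoxymethyl carbon C13. There are four stereocentres, C4 (R), C5 (R), C6 (R) and C8 (S). C4–C5–C6 are contiguous, and C6 and C8 flank the sp2 carbon C7, so with C7 as a carbonyl or carbinol they are a 1,3-anti dioxygenated pair. The sensitive groups are the trisubstituted epoxide facing the C1=C10 alkene across the ring (acid would trigger transannular cyclisation), the butenolide with acidic γ-hydrogens at C6 and C8 and an allylic acetate on C11 (base would eliminate), the enal, and two different esters. The difficulty is closing a ten-membered ring with a cis alkene and a trans-epoxide, and ordering the steps so that no acid-, base- or reductant-labile group is present at the wrong time. The strategy rests on C4 and C5: both are oxygenated and adjacent, so the C4–C5 ring bond can come from the reductive union of a C4 methyl ketone and a C5 aldehyde, and the epoxide from the resulting 4,5-diol.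

## Retrosynthetic reasoning

**47 back to 38 (acyl groups and C14 oxidation).** The C13 acetate is put on last (45 to 47), because an allylic acetate on the butenolide α-carbon would be eliminated by any later base. The enal is formed from 43 only after C8 is acylated; a free C8 hydroxyl next to a C14 aldehyde would close to a five-membered lactol. Diol 39 is therefore silylated at the primary C14 hydroxyl and acylated at C8 in one flask (42), and 39 comes from butenolide 38 by fluoride.

**38 back to 36 and 13 (butenolide, C7=C11).** The C7=C11 bond and the lactone are cut together. The C6 hydroxyl of 36 is esterified with phosphonate acid 13, which carries C11, C12 and C13, and an intramolecular Horner–Wadsworth–Emmons reaction on the C7 ketone of 37 closes the ring. The butenolide is thus absent during the reductive ring closure.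

**36 back to 33 (C7 oxidation level).** A dimethyl ketal would be the shortest mask for C7. It is not used, because a ketal flanked by two oxygenated carbons needs strong aqueous acid for hydrolysis, and the 4,5-epoxide would not survive that. C7 is therefore carried as a triethylsilyl-protected carbinol, which is unmasked with buffered fluoride (34) and oxidised under neutral conditions (35). The C6 PMB ether is then removed oxidatively (36).

**33 back to 31 (epoxide).** The C5–O bond of the epoxide is cut. The cis-diol 31 is mesylated at the secondary C5 hydroxyl (32) and the tertiary C4 alkoxide displaces the mesylate with inversion. This turns the cis-diol into the trans-epoxide without touching C4.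

**31 back to 29 (key disconnection, C4–C5).** The ring is opened between the two carbinol carbons to give keto-aldehyde 29. The forward step must join two electrophilic carbons in a ten-membered closure and set C4 and C5. Precursor 29 contains no enal, lactone or halide, so the two carbonyls are the only groups a one-electron reductant can attack.

**29 back to 27 (carbonyl groups).** The aldehyde comes from primary alcohol 28. The methyl ketone comes from the terminal alkene of 27 by Wacker oxidation, so no ketone has to be protected through the organolithium and hydride steps.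

**27 back to 21 (O6/O8 differentiation and C7).** The two secondary hydroxyls of 22 are told apart by the PMB ether on O5: oxidation closes it onto O6 as a five-membered acetal (23), leaving O8 free for silylation (24). Chelation-controlled reduction then sets the C7 carbinol (25). After C7 silylation (26), reductive opening of the acetal places the PMB group on O6 and frees O5 (27).

**21 back to 14, 15, 4 and 10 (C6 and C8).** The C5–C6 and C8–C9 bonds are cut next to the ketone. Dioxanone 14, as its hydrazone 16 with auxiliary 15, is alkylated first with chloromethyl ether 4 and then with allylic bromide 10. The auxiliary sets both centres and gives the trans (1,3-anti) arrangement.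

**10 back to 5 and 6 (C1=C10 geometry).** An olefination with an α-branched phosphonate would give E/Z mixtures. Instead, the Morita–Baylis–Hillman adduct 7 of 5 and 6 is converted to bromide 8 with allylic transposition. This places the ester (later C14) trans and the bromomethyl group (C9) cis to the chain. Reduction (9) and silylation give 10.

**4 and 13 back to 1, 2 and 11.** Chloromethyl ether 4 comes from 1 and 2 via 3. It provides C5 for the main chain and C13 for phosphonate 12, from which acid 13 is freed under neutral conditions.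

## Alternatives that were turned down

**Alternative 1:** The disconnection is C1–C2 of the fully acylated ring. In the forward step, cathodic reduction with NiBr2(dme) and 4,4′-di-tert-butyl-2,2′-bipyridine would act on open-chain A2, which carries a C1 vinyl iodide and an N-hydroxyphthalimide ester one carbon beyond C2. Loss of CO2 gives a primary C2 radical, capture by the alkenylnickel formed at C1 and reductive elimination give ring A1.
- For: ring closure comes as late as possible, with epoxide, butenolide and both esters in place and the alkene geometry fixed in the vinyl iodide. Only C14 desilylation and oxidation would remain, which is far shorter after ring closure than the chosen route (two steps against thirteen).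
- Against: the C2 radical is six atoms from C7, the β-carbon of the butenolide, so 6-exo conjugate addition or hydrogen abstraction should outrun bimolecular capture by nickel at medium-ring dilution. Zerovalent nickel can also ionise the C13 allylic acetate and open the epoxide, and the cathode can reduce the butenolide.
- Comparison: alternative 1 is stronger on step economy and on alkene geometry. The chosen route closes the ring on a substrate whose only reducible groups are the two carbons to be joined, and it makes C4 and C5 in the same step.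

**Alternative 2:** The disconnection is a ring expansion: C2–C3 is formed and the C5–C10 bond of a cyclohexane is cleaved. In the forward step, KH and 18-crown-6 convert the tertiary alcohol of A4 into its alkoxide, a [3,3] shift opens the six-membered ring, and PhNTf2 traps the C10 enolate as enol triflate A3.
- For: the ring is made by an intramolecular rearrangement driven by enolate formation, with no high dilution. The (4E)-alkene is set by the transition state, so the trans-epoxide could follow by direct epoxidation. On the ring-forming event it is stronger than a ten-membered pinacol closure.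
- Against: A4 needs defined configurations at C5 and C10 as well as C6 and C8, two of them made only to be destroyed. The ring-cis C1(10) geometry requires C9 to be axial in the chair transition state. The enolate has a β-silyloxy group at C8 and can equilibrate and eliminate before triflation. C14 must still be added by carbonylation, and the C7 ketal would have to be hydrolysed next to the acid-labile epoxide.
- Comparison: the chosen route has C14 in place from the start, delivers C4 and C5 already oxygenated, and uses an acyclic precursor made by two auxiliary-controlled alkylations.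

**Alternative 3:** The disconnection is C6–C7, through ring contraction. In the forward step, n-BuLi deprotonates the propargylic C6 of the thirteen-membered propargyl allyl ether A6, and the [2,3]-Wittig shift gives ten-membered cycloalkynol A5 with the C6 hydroxyl and an exocyclic C11=C12 methylene.
- For: a thirteen-membered ether is easier to close than a ten-membered carbocycle, and the contraction runs at low temperature and forms a ring C–C bond with relative control at C6 and C7. On the ring-forming event it is at least as strong as the chosen step.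
- Against: the C4≡C5 alkyne sits in a strained ten-membered ring and would need regio- and stereoselective addition of methyl and hydrogen to an in-ring (E)-alkene, then epoxidation. The exocyclic methylene must be transposed into the ring and C12 oxidised to the lactone carbonyl. Deprotonation at the allylic C12 competes, and the C7 stereocentre is made only to be lost.
- Comparison: the chosen route brings C4 and C5 in at the right oxidation level and leaves the butenolide to a standard phosphonate closure.

Key step: step 21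

## Route

Remark: the lithiated SAMP hydrazone of 14 is assumed to be alkylated with the same facial sense as SAMP hydrazones of simple ketones, which makes each new α-carbon (S) in ketone 21; with the opposite sense the enantiomeric auxiliary would be used.

Hydrazones 16, 18 and 20 are mixtures of C=N isomers. Acetals 23–26 are mixtures at the acetal carbon. Both features are removed later in the route.

Step 1
Reactants: 1 4-methoxybenzyl alcohol; 2 chloromethyl methyl sulfide
Product: 3 1-methoxy-4-{[(methylsulfanyl)methoxy]methyl}benzene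
Conditions: NaH, NaI (cat.), DME, 0 °C → rt
Reagents that add atoms: none
Why: Williamson etherification of the benzylic alkoxide with the α-chloro sulfide gives the O,S-acetal from which the chloromethyl ether can be released without acid.

Step 2
Reactants: 3 1-methoxy-4-{[(methylsulfanyl)methoxy]methyl}benzene
Product: 4 1-[(chloromethoxy)methyl]-4-methoxybenzene
Conditions: SO2Cl2, CH2Cl2, −78 → 0 °C; volatiles removed, used crude
Reagents that add atoms: sulfuryl chloride, O=S(=O)(Cl)Cl
Why: S-chlorination of the O,S-acetal and collapse to the oxocarbenium chloride (chlorinolysis of a methylthiomethyl ether) gives the α-chloro ether without free acid, which the p-methoxybenzyl group would not tolerate.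

Step 3
Reactants: 5 pent-4-enal; 6 methyl acrylate
Product: 7 methyl 3-hydroxy-2-methylidenehept-6-enoate (racemic)
Conditions: DABCO (1 equiv), neat, rt, several days
Reagents that add atoms: none
Why: Morita–Baylis–Hillman reaction joins C1 to C10 and brings C9 and C14 as the methylidene and ester carbons; the carbinol centre is removed in step 4.

Step 4
Reactants: 7 methyl 3-hydroxy-2-methylidenehept-6-enoate
Product: 8 methyl (2Z)-2-(bromomethyl)hepta-2,6-dienoate
Conditions: NBS, Me2S, CH2Cl2, 0 °C → rt
Reagents that add atoms: N-bromosuccinimide, BrN1C(=O)CCC1=O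
Why: the alkoxysulfonium salt formed from the Corey–Kim-type reagent is displaced by bromide with allylic transposition (SN2′); the trisubstituted enoate forms with the ester trans and the bromomethyl group cis to the chain, which is the C1=C10 geometry of the target.

Step 5
Reactants: 8 methyl (2Z)-2-(bromomethyl)hepta-2,6-dienoate
Product: 9 (2Z)-2-(bromomethyl)hepta-2,6-dien-1-ol
Conditions: i-Bu2AlH (2.2 equiv), CH2Cl2, −78 °C; aq. potassium sodium tartrate
Reagents that add atoms: none
Why: 1,2-reduction of the conjugated ester by i-Bu2AlH at −78 °C is faster than attack on the allylic bromide, and the alkene geometry is not touched.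

Step 6
Reactants: 9 (2Z)-2-(bromomethyl)hepta-2,6-dien-1-ol
Product: 10 {[(2Z)-2-(bromomethyl)hepta-2,6-dien-1-yl]oxy}tri(propan-2-yl)silane
Conditions: i-Pr3SiOTf, 2,6-lutidine, CH2Cl2, −78 °C
Reagents that add atoms: triisopropylsilyl triflate, CC(C)[Si](C(C)C)(C(C)C)OS(=O)(=O)C(F)(F)F
Why: silylation with a triflate and a hindered pyridine avoids nucleophilic bases that would displace the allylic bromide; the triisopropylsilyl ether on O14 is chosen to survive the later aqueous acid and the selective removal of the C7 silyl group.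

Step 7
Reactants: 11 prop-2-en-1-yl (diethoxyphosphoryl)acetate; 4 1-[(chloromethoxy)methyl]-4-methoxybenzene
Product: 12 prop-2-en-1-yl 2-(diethoxyphosphoryl)-3-[(4-methoxyphenyl)methoxy]propanoate (racemic)
Conditions: NaH, THF, 0 °C → rt
Reagents that add atoms: none
Why: C-alkylation of the phosphonoacetate anion by the reactive α-chloro ether places the protected C13 oxygen on the future C11; the new centre is lost in step 28.

Step 8
Reactants: 12 prop-2-en-1-yl 2-(diethoxyphosphoryl)-3-[(4-methoxyphenyl)methoxy]propanoate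
Product: 13 2-(diethoxyphosphoryl)-3-[(4-methoxyphenyl)methoxy]propanoic acid (racemic)
Conditions: Pd(PPh3)4 (5 mol%), morpholine, THF, rt; mild acidic extraction
Reagents that add atoms: none
Why: Tsuji–Trost deallylation frees the acid under neutral conditions and avoids the β-elimination of the alkoxide that hydroxide would risk on this C–H acidic β-alkoxy ester.

Step 9
Reactants: 14 2,2-dimethyl-1,3-dioxan-5-one; 15 (2S)-2-(methoxymethyl)pyrrolidin-1-amine (SAMP)
Product: 16 (2S)-N-(2,2-dimethyl-1,3-dioxan-5-ylidene)-2-(methoxymethyl)pyrrolidin-1-amine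
Conditions: benzene, reflux, Dean–Stark trap
Reagents that add atoms: none
Why: hydrazone condensation attaches the chiral auxiliary that controls both α-alkylations.

Step 10
Reactants: 16 (2S)-N-(2,2-dimethyl-1,3-dioxan-5-ylidene)-2-(methoxymethyl)pyrrolidin-1-amine; 4 1-[(chloromethoxy)methyl]-4-methoxybenzene
Product: 18 (2S)-N-[(4R)-4-{[(4-methoxyphenyl)methoxy]methyl}-2,2-dimethyl-1,3-dioxan-5-ylidene]-2-(methoxymethyl)pyrrolidin-1-amine, via lithium aza-enolate 17 (not isolated)
Conditions: t-BuLi, THF, −78 °C; then 4, −100 °C → rt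
Reagents that add atoms: none
Why: Enders SAMP-hydrazone alkylation; the lithium-chelated aza-enolate is attacked on the face away from the methoxymethyl-bearing pyrrolidine, which sets C6 (descriptor R in the hydrazone, S in the ketone) and adds C5 with its PMB-protected oxygen.

Step 11
Reactants: 18 (2S)-N-[(4R)-4-{[(4-methoxyphenyl)methoxy]methyl}-2,2-dimethyl-1,3-dioxan-5-ylidene]-2-(methoxymethyl)pyrrolidin-1-amine; 10 {[(2Z)-2-(bromomethyl)hepta-2,6-dien-1-yl]oxy}tri(propan-2-yl)silane
Product: 20 (2S)-N-[(4R,6S)-4-{[(4-methoxyphenyl)methoxy]methyl}-2,2-dimethyl-6-[(2E)-2-({[tri(propan-2-yl)silyl]oxy}methyl)hepta-2,6-dien-1-yl]-1,3-dioxan-5-ylidene]-2-(methoxymethyl)pyrrolidin-1-amine, via lithium aza-enolate 19 (not isolated)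
Conditions: t-BuLi, THF, −78 °C; then 10, −100 °C → rt
Reagents that add atoms: none
Why: the second deprotonation occurs at the unsubstituted α′-carbon and SN2 alkylation by the primary allylic bromide under the same auxiliary control forms C8–C9, sets C8 (S) and gives the trans-4,6-disubstituted dioxane.

Step 12
Reactants: 20 bis-alkylated hydrazone
Product: 21 (4S,6S)-4-{[(4-methoxyphenyl)methoxy]methyl}-2,2-dimethyl-6-[(2E)-2-({[tri(propan-2-yl)silyl]oxy}methyl)hepta-2,6-dien-1-yl]-1,3-dioxan-5-one
Conditions: sat. aq. oxalic acid, Et2O, rt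
Reagents that add atoms: water, O
Why: two-phase hydrolysis of the hydrazone is mild enough to keep the acetonide and both α-stereocentres; the auxiliary is recovered.

Step 13
Reactants: 21 trans-dioxanone
Product: 22 (2S,4S,6E)-2,4-dihydroxy-1-[(4-methoxyphenyl)methoxy]-6-({[tri(propan-2-yl)silyl]oxy}methyl)undeca-6,10-dien-3-one
Conditions: 1 M HCl, THF, rt
Reagents that add atoms: none
Why: the trans-acetonide is forced into a twist-boat and hydrolyses readily in dilute acid, which the PMB and triisopropylsilyl ethers tolerate and which does not enolise the α,α′-dioxygenated ketone.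

Step 14
Reactants: 22 dihydroxy ketone
Product: 23 (2S,4E)-2-hydroxy-1-[(2RS,4S)-2-(4-methoxyphenyl)-1,3-dioxolan-4-yl]-4-({[tri(propan-2-yl)silyl]oxy}methyl)nona-4,8-dien-1-one
Conditions: DDQ (1.2 equiv), 4 Å MS, CH2Cl2, 0 °C
Reagents that add atoms: none
Why: oxidation of the PMB ether to its benzylic oxocarbenium ion under anhydrous conditions, trapped by the neighbouring C6 hydroxyl as a five-membered p-methoxybenzylidene acetal; only O6 can close a five-membered ring, so O6 and O8 become distinguishable.

Step 15
Reactants: 23 acetal hydroxy ketone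
Product: 24 (2S,4E)-2-{[tert-butyl(dimethyl)silyl]oxy}-1-[(2RS,4S)-2-(4-methoxyphenyl)-1,3-dioxolan-4-yl]-4-({[tri(propan-2-yl)silyl]oxy}methyl)nona-4,8-dien-1-one
Conditions: t-BuMe2SiOTf, 2,6-lutidine, CH2Cl2, −78 °C
Reagents that add atoms: tert-butyldimethylsilyl triflate, CC(C)(C)[Si](C)(C)OS(=O)(=O)C(F)(F)F
Why: silylation of the only free hydroxyl (O8) at low temperature, where the acetal and the α-stereocentres are not affected.

Step 16
Reactants: 24 silyloxy ketone
Product: 25 (1S,2S,4E)-2-{[tert-butyl(dimethyl)silyl]oxy}-1-[(2RS,4S)-2-(4-methoxyphenyl)-1,3-dioxolan-4-yl]-4-({[tri(propan-2-yl)silyl]oxy}methyl)nona-4,8-dien-1-ol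
Conditions: Zn(BH4)2, Et2O, −30 → 0 °C
Reagents that add atoms: none
Why: chelation-controlled reduction: zinc bridges the C7 carbonyl and the acetal oxygen O6 and hydride enters anti to C5, which is also the Felkin–Anh face with respect to the silyloxy-bearing C8, so both neighbours favour the (7S) carbinol; this centre is removed by oxidation in step 25.

Step 17
Reactants: 25 C7 alcohol
Product: 26 (2RS,4S)-4-[(1S,2S,4E)-2-{[tert-butyl(dimethyl)silyl]oxy}-1-[(triethylsilyl)oxy]-4-({[tri(propan-2-yl)silyl]oxy}methyl)nona-4,8-dien-1-yl]-2-(4-methoxyphenyl)-1,3-dioxolane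
Conditions: Et3SiOTf, 2,6-lutidine, CH2Cl2, −78 → 0 °C
Reagents that add atoms: triethylsilyl triflate, CC[Si](CC)(CC)OS(=O)(=O)C(F)(F)F
Why: the triethylsilyl ether masks C7 through the reductive steps and can later be removed in the presence of the tert-butyldimethylsilyl and triisopropylsilyl ethers.

Step 18
Reactants: 26 fully protected acetal
Product: 27 (2S,3S,4S,6E)-4-{[tert-butyl(dimethyl)silyl]oxy}-2-[(4-methoxyphenyl)methoxy]-3-[(triethylsilyl)oxy]-6-({[tri(propan-2-yl)silyl]oxy}methyl)undeca-6,10-dien-1-ol
Conditions: i-Bu2AlH (4 equiv), CH2Cl2, −78 → 0 °C; aq. potassium sodium tartrate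
Reagents that add atoms: none
Why: reductive opening of the p-methoxybenzylidene acetal; aluminium coordinates the less hindered primary oxygen, so hydride delivery leaves the PMB group on the secondary O6 and frees O5.

Step 19
Reactants: 27 primary alcohol with terminal alkene
Product: 28 (5E,8S,9S,10S)-8-{[tert-butyl(dimethyl)silyl]oxy}-11-hydroxy-10-[(4-methoxyphenyl)methoxy]-9-[(triethylsilyl)oxy]-6-({[tri(propan-2-yl)silyl]oxy}methyl)undec-5-en-2-one
Conditions: PdCl2 (10 mol%), Cu(OAc)2 (20 mol%), O2 (1 atm), DMA/H2O 7:1, rt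
Reagents that add atoms: water, O
Why: Tsuji–Wacker oxidation is selective for the monosubstituted alkene over the trisubstituted one and gives the C4 methyl ketone; the acetate co-oxidant keeps the medium mild enough for the silyl ethers.

Step 20
Reactants: 28 hydroxy ketone
Product: 29 (2R,3S,4S,6E)-4-{[tert-butyl(dimethyl)silyl]oxy}-2-[(4-methoxyphenyl)methoxy]-10-oxo-3-[(triethylsilyl)oxy]-6-({[tri(propan-2-yl)silyl]oxy}methyl)undec-6-enal
Conditions: Dess–Martin periodinane, NaHCO3, CH2Cl2, 0 °C → rt; used directly
Reagents that add atoms: none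
Why: buffered Dess–Martin oxidation gives the α-alkoxy aldehyde without epimerising C6; the β-oxygen at C7 is a silyl ether and is not eliminated.

Step 21
Reactants: 29 keto-aldehyde
Product: 31 (4R,5S,6S,7S,8S)-8-(tert-butyldimethylsilyloxy)-6-(4-methoxybenzyloxy)-7-(triethylsilyloxy)-14-(triisopropylsilyloxy)-11,12,13-trinorgermacr-1(10)E-ene-4,5-diol, via bis(diiodosamarium) diolate 30 (not isolated)
Conditions: SmI2 (4 equiv, 0.1 M in THF), THF, rt; 29 added by syringe pump over 8 h (final 2 mM); then aq. NaHCO3
Reagents that add atoms: none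
Why: Electron transfer from SmI2 to the aldehyde, the more easily reduced carbonyl, gives a C5 ketyl bound to trivalent samarium; it adds to the samarium-coordinated C4 ketone and a second electron gives diolate 30, which is hydrolysed on work-up. The closest known reaction type is the SmI2-mediated intramolecular pinacol coupling of keto-aldehydes, established for five- to eight-membered rings and extended to larger rings with this reagent and with low-valent titanium. The ten-membered ring closes in a 10-exo-trig mode (ketyl carbon onto carbonyl carbon) and is kept intramolecular by slow addition at high dilution; the cis C1=C10 alkene and the three contiguous branched carbons C6–C8 restrict the chain to folded conformations. C5 is controlled by chelation: the ketyl oxygen and the C6 ether oxygen bind the same samarium and C4 approaches on the side of the C6 hydrogen, anti to C7, which gives the 5,6-threo (5S) arrangement. C4 is controlled by the samarium bridge between the two oxygens at the moment of bond formation, which places them syn and gives the cis-diol (4R). The step needs ketyl formation at the aldehyde only, and 29 has no enal, lactone or halide, while its ethers and alkene are inert to SmI2. Leaving out HMPA and proton donors keeps simple reduction, loss of the α-PMB-oxy group and ketyl addition to the C1=C10 alkene slow.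

Step 22
Reactants: 31 cis-4,5-diol
Product: 32 (4R,5S,6R,7S,8S)-8-(tert-butyldimethylsilyloxy)-4-hydroxy-6-(4-methoxybenzyloxy)-7-(triethylsilyloxy)-14-(triisopropylsilyloxy)-11,12,13-trinorgermacr-1(10)E-en-5-yl methanesulfonate
Conditions: MsCl, Et3N, CH2Cl2, −20 → 0 °C
Reagents that add atoms: methanesulfonyl chloride, CS(=O)(=O)Cl
Why: sulfonylation of the secondary C5 hydroxyl; the tertiary C4 hydroxyl does not react under these conditions.

Step 23
Reactants: 32 hydroxy mesylate
Product: 33 (4R,5R,6S,7S,8S)-8-(tert-butyldimethylsilyloxy)-4,5-epoxy-6-(4-methoxybenzyloxy)-7-(triethylsilyloxy)-14-(triisopropylsilyloxy)-11,12,13-trinorgermacr-1(10)E-ene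
Conditions: K2CO3, MeOH, 0 °C → rt
Reagents that add atoms: none
Why: intramolecular SN2 displacement (3-exo-tet) of the C5 mesylate by the C4 alkoxide with inversion at C5 turns the cis-diol into the trans-epoxide; the anti-periplanar O–C4–C5–O conformer has C3 and C6 transoid, which a ten-membered ring can adopt, and no vicinal free hydroxyl is present that could cause silyl migration.

Step 24
Reactants: 33 epoxide
Product: 34 (4R,5R,6R,7S,8S)-8-(tert-butyldimethylsilyloxy)-4,5-epoxy-6-(4-methoxybenzyloxy)-14-(triisopropylsilyloxy)-11,12,13-trinorgermacr-1(10)E-en-7-ol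
Conditions: HF·pyridine, excess pyridine, THF, 0 °C
Reagents that add atoms: none
Why: buffered fluoride removes the secondary triethylsilyl ether faster than the tert-butyldimethylsilyl and triisopropylsilyl ethers, and the excess pyridine protects the epoxide.

Step 25
Reactants: 34 C7 alcohol
Product: 35 (4R,5R,6S,8S)-8-(tert-butyldimethylsilyloxy)-4,5-epoxy-6-(4-methoxybenzyloxy)-14-(triisopropylsilyloxy)-11,12,13-trinorgermacr-1(10)E-en-7-one
Conditions: Dess–Martin periodinane, NaHCO3, CH2Cl2, 0 °C → rt
Reagents that add atoms: none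
Why: neutral oxidation gives the C7 ketone without acid or base, so the epoxide and the α-stereocentres C6 and C8 are preserved.

Step 26
Reactants: 35 C7 ketone
Product: 36 (4R,5R,6S,8S)-8-(tert-butyldimethylsilyloxy)-4,5-epoxy-6-hydroxy-14-(triisopropylsilyloxy)-11,12,13-trinorgermacr-1(10)E-en-7-one
Conditions: DDQ, CH2Cl2/pH 7 buffer 10:1, 0 °C → rt
Reagents that add atoms: none
Why: oxidative cleavage of the PMB ether in buffered medium frees the C6 hydroxyl without acid or base.

Step 27
Reactants: 36 α-hydroxy ketone; 13 2-(diethoxyphosphoryl)-3-[(4-methoxyphenyl)methoxy]propanoic acid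
Product: 37 (4R,5R,6S,8S)-8-(tert-butyldimethylsilyloxy)-4,5-epoxy-7-oxo-14-(triisopropylsilyloxy)-11,12,13-trinorgermacr-1(10)E-en-6-yl (2RS)-2-(diethoxyphosphoryl)-3-[(4-methoxyphenyl)methoxy]propanoate
Conditions: DCC, DMAP (cat.), CH2Cl2, 0 °C → rt
Reagents that add atoms: none
Why: Steglich esterification of the secondary C6 hydroxyl under nearly neutral conditions attaches C11, C12 and C13 next to the C7 ketone.

Step 28
Reactants: 37 phosphonate ester
Product: 38 (4R,5R,6R,8S)-8-(tert-butyldimethylsilyloxy)-4,5-epoxy-13-(4-methoxybenzyloxy)-14-(triisopropylsilyloxy)germacra-1(10)E,7(11)-dien-12,6-olide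
Conditions: LiCl, i-Pr2NEt, MeCN, 0 °C → rt
Reagents that add atoms: none
Why: intramolecular Horner–Wadsworth–Emmons reaction under Masamune–Roush conditions; the lithium-chelated phosphonate is deprotonated by the weak amine base in preference to the hindered C6 and C8 methines, and five-membered ring closure onto C7 gives the tetrasubstituted butenolide.

Step 29
Reactants: 38 bis-silylated butenolide
Product: 39 (4R,5R,6R,8S)-4,5-epoxy-8,14-dihydroxy-13-(4-methoxybenzyloxy)germacra-1(10)E,7(11)-dien-12,6-olide
Conditions: Bu4NF, AcOH (1:1), THF, 0 °C → rt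
Reagents that add atoms: none
Why: acetic-acid-buffered fluoride removes both silyl ethers while keeping the medium non-basic for the butenolide and non-acidic for the epoxide.

Step 30
Reactants: 39 diol; 40 3-methylbutanoic anhydride
Product: 42 (4R,5R,6R,8S)-4,5-epoxy-13-(4-methoxybenzyloxy)-8-(3-methylbutanoyloxy)-14-(triethylsilyloxy)germacra-1(10)E,7(11)-dien-12,6-olide, via 14-O-triethylsilyl ether 41 (not isolated)
Conditions: Et3SiCl (1.05 equiv), imidazole, CH2Cl2, −78 → −40 °C; then 40, DMAP, −20 °C → rt
Reagents that add atoms: triethylsilyl chloride, CC[Si](Cl)(CC)CC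
Why: the primary allylic hydroxyl is silylated selectively at low temperature and the remaining hindered C8 hydroxyl is then acylated under DMAP catalysis; acylating C8 before C14 is oxidised avoids an 8-hydroxy-14-aldehyde, which would close to a lactol.

Step 31
Reactants: 42 C14 silyl ether
Product: 43 (4R,5R,6R,8S)-4,5-epoxy-14-hydroxy-13-(4-methoxybenzyloxy)-8-(3-methylbutanoyloxy)germacra-1(10)E,7(11)-dien-12,6-olide
Conditions: HF·pyridine, excess pyridine, THF, 0 °C
Reagents that add atoms: none
Why: a primary triethylsilyl ether is cleaved within minutes by buffered fluoride, which leaves the esters, the epoxide and the PMB ether untouched.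

Step 32
Reactants: 43 allylic alcohol
Product: 44 (4R,5R,6R,8S)-4,5-epoxy-13-(4-methoxybenzyloxy)-8-(3-methylbutanoyloxy)-14-oxogermacra-1(10)E,7(11)-dien-12,6-olide
Conditions: MnO2 (activated, excess), CH2Cl2, rt
Reagents that add atoms: none
Why: neutral, selective oxidation of the primary allylic alcohol to the enal; the enal already has the more stable geometry with the formyl group trans to C2.

Step 33
Reactants: 44 enal
Product: 45 (4R,5R,6R,8S)-4,5-epoxy-13-hydroxy-8-(3-methylbutanoyloxy)-14-oxogermacra-1(10)E,7(11)-dien-12,6-olide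
Conditions: DDQ, CH2Cl2/pH 7 buffer 10:1, 0 °C → rt
Reagents that add atoms: none
Why: oxidative PMB cleavage is compatible with the enal, the butenolide, the epoxide and the ester and frees the C13 hydroxyl.

Step 34
Reactants: 45 C13 alcohol; 46 acetic anhydride
Product: 47 (4R,5R,6R,8S)-13-acetoxy-4,5-epoxy-8-(3-methylbutanoyloxy)-14-oxogermacra-1(10)E,7(11)-dien-12,6-olide (CNP0289605.1)
Conditions: pyridine, DMAP (cat.), CH2Cl2, 0 °C
Reagents that add atoms: none
Why: acetylation of the primary allylic alcohol under mild conditions is placed last so that the base-labile allylic acetate on the butenolide meets no further reagent.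

## Compound list

1 | 4-methoxybenzyl alcohol | COc1ccc(CO)cc1 | starting material
2 | chloromethyl methyl sulfide | CSCCl | starting material
3 | 1-methoxy-4-{[(methylsulfanyl)methoxy]methyl}benzene | COc1ccc(COCSC)cc1 | intermediate
4 | 1-[(chloromethoxy)methyl]-4-methoxybenzene | COc1ccc(COCCl)cc1 | intermediate
5 | pent-4-enal | C=CCCC=O | starting material
6 | methyl acrylate | C=CC(=O)OC | starting material
7 | methyl 3-hydroxy-2-methylidenehept-6-enoate (racemic) | C=CCCC(O)C(=C)C(=O)OC | intermediate
8 | methyl (2Z)-2-(bromomethyl)hepta-2,6-dienoate | C=CCC/C=C(\CBr)C(=O)OC | intermediate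
9 | (2Z)-2-(bromomethyl)hepta-2,6-dien-1-ol | C=CCC/C=C(\CBr)CO | intermediate
10 | {[(2Z)-2-(bromomethyl)hepta-2,6-dien-1-yl]oxy}tri(propan-2-yl)silane | C=CCC/C=C(\CBr)CO[Si](C(C)C)(C(C)C)C(C)C | intermediate
11 | prop-2-en-1-yl (diethoxyphosphoryl)acetate | C=CCOC(=O)CP(=O)(OCC)OCC | starting material
12 | prop-2-en-1-yl 2-(diethoxyphosphoryl)-3-[(4-methoxyphenyl)methoxy]propanoate (racemic) | C=CCOC(=O)C(COCc1ccc(OC)cc1)P(=O)(OCC)OCC | intermediate
13 | 2-(diethoxyphosphoryl)-3-[(4-methoxyphenyl)methoxy]propanoic acid (racemic) | OC(=O)C(COCc1ccc(OC)cc1)P(=O)(OCC)OCC | intermediate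
14 | 2,2-dimethyl-1,3-dioxan-5-one | CC1(C)OCC(=O)CO1 | starting material
15 | (2S)-2-(methoxymethyl)pyrrolidin-1-amine (SAMP) | COC[C@@H]1CCCN1N | starting material
16 | (2S)-N-(2,2-dimethyl-1,3-dioxan-5-ylidene)-2-(methoxymethyl)pyrrolidin-1-amine | COC[C@@H]1CCCN1N=C1COC(C)(C)OC1 | intermediate
17 | lithium aza-enolate of 16 | COC[C@@H]1CCCN1N([Li])C1=COC(C)(C)OC1 | intermediate
18 | (2S)-N-[(4R)-4-{[(4-methoxyphenyl)methoxy]methyl}-2,2-dimethyl-1,3-dioxan-5-ylidene]-2-(methoxymethyl)pyrrolidin-1-amine | COC[C@@H]1CCCN1N=C1COC(C)(C)O[C@H]1COCc1ccc(OC)cc1 | intermediate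
19 | lithium aza-enolate of 18 (4R) | COC[C@@H]1CCCN1N([Li])C1=COC(C)(C)O[C@H]1COCc1ccc(OC)cc1 | intermediate
20 | (2S)-N-[(4R,6S)-4-{[(4-methoxyphenyl)methoxy]methyl}-2,2-dimethyl-6-[(2E)-2-({[tri(propan-2-yl)silyl]oxy}methyl)hepta-2,6-dien-1-yl]-1,3-dioxan-5-ylidene]-2-(methoxymethyl)pyrrolidin-1-amine | COC[C@@H]1CCCN1N=C1[C@H](C/C(CO[Si](C(C)C)(C(C)C)C(C)C)=C\CCC=C)OC(C)(C)O[C@H]1COCc1ccc(OC)cc1 | intermediate
21 | (4S,6S)-4-{[(4-methoxyphenyl)methoxy]methyl}-2,2-dimethyl-6-[(2E)-2-({[tri(propan-2-yl)silyl]oxy}methyl)hepta-2,6-dien-1-yl]-1,3-dioxan-5-one | COc1ccc(COC[C@@H]2OC(C)(C)O[C@@H](C/C(CO[Si](C(C)C)(C(C)C)C(C)C)=C\CCC=C)C2=O)cc1 | intermediate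
22 | (2S,4S,6E)-2,4-dihydroxy-1-[(4-methoxyphenyl)methoxy]-6-({[tri(propan-2-yl)silyl]oxy}methyl)undeca-6,10-dien-3-one | COc1ccc(COC[C@H](O)C(=O)[C@@H](O)C/C(CO[Si](C(C)C)(C(C)C)C(C)C)=C\CCC=C)cc1 | intermediate
23 | (2S,4E)-2-hydroxy-1-[(2RS,4S)-2-(4-methoxyphenyl)-1,3-dioxolan-4-yl]-4-({[tri(propan-2-yl)silyl]oxy}methyl)nona-4,8-dien-1-one | COc1ccc(C2OC[C@H](O2)C(=O)[C@@H](O)C/C(CO[Si](C(C)C)(C(C)C)C(C)C)=C\CCC=C)cc1 | intermediate
24 | (2S,4E)-2-{[tert-butyl(dimethyl)silyl]oxy}-1-[(2RS,4S)-2-(4-methoxyphenyl)-1,3-dioxolan-4-yl]-4-({[tri(propan-2-yl)silyl]oxy}methyl)nona-4,8-dien-1-one | COc1ccc(C2OC[C@H](O2)C(=O)[C@@H](O[Si](C)(C)C(C)(C)C)C/C(CO[Si](C(C)C)(C(C)C)C(C)C)=C\CCC=C)cc1 | intermediate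
25 | (1S,2S,4E)-2-{[tert-butyl(dimethyl)silyl]oxy}-1-[(2RS,4S)-2-(4-methoxyphenyl)-1,3-dioxolan-4-yl]-4-({[tri(propan-2-yl)silyl]oxy}methyl)nona-4,8-dien-1-ol | COc1ccc(C2OC[C@H](O2)[C@H](O)[C@@H](O[Si](C)(C)C(C)(C)C)C/C(CO[Si](C(C)C)(C(C)C)C(C)C)=C\CCC=C)cc1 | intermediate
26 | (2RS,4S)-4-[(1S,2S,4E)-2-{[tert-butyl(dimethyl)silyl]oxy}-1-[(triethylsilyl)oxy]-4-({[tri(propan-2-yl)silyl]oxy}methyl)nona-4,8-dien-1-yl]-2-(4-methoxyphenyl)-1,3-dioxolane | COc1ccc(C2OC[C@H](O2)[C@H](O[Si](CC)(CC)CC)[C@@H](O[Si](C)(C)C(C)(C)C)C/C(CO[Si](C(C)C)(C(C)C)C(C)C)=C\CCC=C)cc1 | intermediate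
27 | (2S,3S,4S,6E)-4-{[tert-butyl(dimethyl)silyl]oxy}-2-[(4-methoxyphenyl)methoxy]-3-[(triethylsilyl)oxy]-6-({[tri(propan-2-yl)silyl]oxy}methyl)undeca-6,10-dien-1-ol | OC[C@H](OCc1ccc(OC)cc1)[C@H](O[Si](CC)(CC)CC)[C@@H](O[Si](C)(C)C(C)(C)C)C/C(CO[Si](C(C)C)(C(C)C)C(C)C)=C\CCC=C | intermediate
28 | (5E,8S,9S,10S)-8-{[tert-butyl(dimethyl)silyl]oxy}-11-hydroxy-10-[(4-methoxyphenyl)methoxy]-9-[(triethylsilyl)oxy]-6-({[tri(propan-2-yl)silyl]oxy}methyl)undec-5-en-2-one | OC[C@H](OCc1ccc(OC)cc1)[C@H](O[Si](CC)(CC)CC)[C@@H](O[Si](C)(C)C(C)(C)C)C/C(CO[Si](C(C)C)(C(C)C)C(C)C)=C\CCC(C)=O | intermediate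
29 | (2R,3S,4S,6E)-4-{[tert-butyl(dimethyl)silyl]oxy}-2-[(4-methoxyphenyl)methoxy]-10-oxo-3-[(triethylsilyl)oxy]-6-({[tri(propan-2-yl)silyl]oxy}methyl)undec-6-enal | O=C[C@H](OCc1ccc(OC)cc1)[C@H](O[Si](CC)(CC)CC)[C@@H](O[Si](C)(C)C(C)(C)C)C/C(CO[Si](C(C)C)(C(C)C)C(C)C)=C\CCC(C)=O | intermediate
30 | bis(diiodosamarium) 4,5-diolate of 31 | C[C@@]1(O[Sm](I)I)CC/C=C(CO[Si](C(C)C)(C(C)C)C(C)C)\C[C@H](O[Si](C)(C)C(C)(C)C)[C@@H](O[Si](CC)(CC)CC)[C@@H](OCc2ccc(OC)cc2)[C@@H]1O[Sm](I)I | intermediate
31 | (4R,5S,6S,7S,8S)-8-(tert-butyldimethylsilyloxy)-6-(4-methoxybenzyloxy)-7-(triethylsilyloxy)-14-(triisopropylsilyloxy)-11,12,13-trinorgermacr-1(10)E-ene-4,5-diol | C[C@@]1(O)CC/C=C(CO[Si](C(C)C)(C(C)C)C(C)C)\C[C@H](O[Si](C)(C)C(C)(C)C)[C@@H](O[Si](CC)(CC)CC)[C@@H](OCc2ccc(OC)cc2)[C@@H]1O | intermediate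
32 | (4R,5S,6R,7S,8S)-8-(tert-butyldimethylsilyloxy)-4-hydroxy-6-(4-methoxybenzyloxy)-7-(triethylsilyloxy)-14-(triisopropylsilyloxy)-11,12,13-trinorgermacr-1(10)E-en-5-yl methanesulfonate | C[C@@]1(O)CC/C=C(CO[Si](C(C)C)(C(C)C)C(C)C)\C[C@H](O[Si](C)(C)C(C)(C)C)[C@@H](O[Si](CC)(CC)CC)[C@@H](OCc2ccc(OC)cc2)[C@@H]1OS(C)(=O)=O | intermediate
33 | (4R,5R,6S,7S,8S)-8-(tert-butyldimethylsilyloxy)-4,5-epoxy-6-(4-methoxybenzyloxy)-7-(triethylsilyloxy)-14-(triisopropylsilyloxy)-11,12,13-trinorgermacr-1(10)E-ene | C[C@@]12CC/C=C(CO[Si](C(C)C)(C(C)C)C(C)C)\C[C@H](O[Si](C)(C)C(C)(C)C)[C@@H](O[Si](CC)(CC)CC)[C@@H](OCc3ccc(OC)cc3)[C@H]1O2 | intermediate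
34 | (4R,5R,6R,7S,8S)-8-(tert-butyldimethylsilyloxy)-4,5-epoxy-6-(4-methoxybenzyloxy)-14-(triisopropylsilyloxy)-11,12,13-trinorgermacr-1(10)E-en-7-ol | C[C@@]12CC/C=C(CO[Si](C(C)C)(C(C)C)C(C)C)\C[C@H](O[Si](C)(C)C(C)(C)C)[C@@H](O)[C@@H](OCc3ccc(OC)cc3)[C@H]1O2 | intermediate
35 | (4R,5R,6S,8S)-8-(tert-butyldimethylsilyloxy)-4,5-epoxy-6-(4-methoxybenzyloxy)-14-(triisopropylsilyloxy)-11,12,13-trinorgermacr-1(10)E-en-7-one | C[C@@]12CC/C=C(CO[Si](C(C)C)(C(C)C)C(C)C)\C[C@H](O[Si](C)(C)C(C)(C)C)C(=O)[C@@H](OCc3ccc(OC)cc3)[C@H]1O2 | intermediate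
36 | (4R,5R,6S,8S)-8-(tert-butyldimethylsilyloxy)-4,5-epoxy-6-hydroxy-14-(triisopropylsilyloxy)-11,12,13-trinorgermacr-1(10)E-en-7-one | C[C@@]12CC/C=C(CO[Si](C(C)C)(C(C)C)C(C)C)\C[C@H](O[Si](C)(C)C(C)(C)C)C(=O)[C@@H](O)[C@H]1O2 | intermediate
37 | (4R,5R,6S,8S)-8-(tert-butyldimethylsilyloxy)-4,5-epoxy-7-oxo-14-(triisopropylsilyloxy)-11,12,13-trinorgermacr-1(10)E-en-6-yl (2RS)-2-(diethoxyphosphoryl)-3-[(4-methoxyphenyl)methoxy]propanoate | C[C@@]12CC/C=C(CO[Si](C(C)C)(C(C)C)C(C)C)\C[C@H](O[Si](C)(C)C(C)(C)C)C(=O)[C@@H](OC(=O)C(COCc3ccc(OC)cc3)P(=O)(OCC)OCC)[C@H]1O2 | intermediate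
38 | (4R,5R,6R,8S)-8-(tert-butyldimethylsilyloxy)-4,5-epoxy-13-(4-methoxybenzyloxy)-14-(triisopropylsilyloxy)germacra-1(10)E,7(11)-dien-12,6-olide | C[C@@]12CC/C=C(CO[Si](C(C)C)(C(C)C)C(C)C)\C[C@H](O[Si](C)(C)C(C)(C)C)C3=C(COCc4ccc(OC)cc4)C(=O)O[C@H]3[C@H]1O2 | intermediate
39 | (4R,5R,6R,8S)-4,5-epoxy-8,14-dihydroxy-13-(4-methoxybenzyloxy)germacra-1(10)E,7(11)-dien-12,6-olide | C[C@@]12CC/C=C(CO)\C[C@H](O)C3=C(COCc4ccc(OC)cc4)C(=O)O[C@H]3[C@H]1O2 | intermediate
40 | 3-methylbutanoic anhydride | CC(C)CC(=O)OC(=O)CC(C)C | starting material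
41 | (4R,5R,6R,8S)-4,5-epoxy-8-hydroxy-13-(4-methoxybenzyloxy)-14-(triethylsilyloxy)germacra-1(10)E,7(11)-dien-12,6-olide | C[C@@]12CC/C=C(CO[Si](CC)(CC)CC)\C[C@H](O)C3=C(COCc4ccc(OC)cc4)C(=O)O[C@H]3[C@H]1O2 | intermediate
42 | (4R,5R,6R,8S)-4,5-epoxy-13-(4-methoxybenzyloxy)-8-(3-methylbutanoyloxy)-14-(triethylsilyloxy)germacra-1(10)E,7(11)-dien-12,6-olide | C[C@@]12CC/C=C(CO[Si](CC)(CC)CC)\C[C@H](OC(=O)CC(C)C)C3=C(COCc4ccc(OC)cc4)C(=O)O[C@H]3[C@H]1O2 | intermediate
43 | (4R,5R,6R,8S)-4,5-epoxy-14-hydroxy-13-(4-methoxybenzyloxy)-8-(3-methylbutanoyloxy)germacra-1(10)E,7(11)-dien-12,6-olide | C[C@@]12CC/C=C(CO)\C[C@H](OC(=O)CC(C)C)C3=C(COCc4ccc(OC)cc4)C(=O)O[C@H]3[C@H]1O2 | intermediate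
44 | (4R,5R,6R,8S)-4,5-epoxy-13-(4-methoxybenzyloxy)-8-(3-methylbutanoyloxy)-14-oxogermacra-1(10)E,7(11)-dien-12,6-olide | C[C@@]12CC/C=C(C=O)\C[C@H](OC(=O)CC(C)C)C3=C(COCc4ccc(OC)cc4)C(=O)O[C@H]3[C@H]1O2 | intermediate
45 | (4R,5R,6R,8S)-4,5-epoxy-13-hydroxy-8-(3-methylbutanoyloxy)-14-oxogermacra-1(10)E,7(11)-dien-12,6-olide | C[C@@]12CC/C=C(C=O)\C[C@H](OC(=O)CC(C)C)C3=C(CO)C(=O)O[C@H]3[C@H]1O2 | intermediate
46 | acetic anhydride | CC(=O)OC(C)=O | starting material
47 | (4R,5R,6R,8S)-13-acetoxy-4,5-epoxy-8-(3-methylbutanoyloxy)-14-oxogermacra-1(10)E,7(11)-dien-12,6-olide (CNP0289605.1) | CC(=O)OCC1=C2[C@@H](OC(=O)CC(C)C)C/C(C=O)=C\CC[C@@]3(C)O[C@@H]3[C@@H]2OC1=O | target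

## Step count and least certain steps

Total: 34 steps. Longest linear sequence: 28 steps (steps 3–6, then 11–34, from 5 and 6 to 47).

**Step 21 (key step).** The most likely failure is poor facial control at the ketyl carbon: if chelation to the C6 ether is weak, the ring closes with C5 epimeric (trans-diol). Slow closure would also let the ketyl be reduced, lose the α-PMB-oxy group or add to the C1=C10 alkene. The fallback sets C5 by hydride delivery instead of by the ketyl addition. It sets out from 29: the pinacol product epimeric at C5, (4R,5R)-diol F1, is oxidised with Dess–Martin periodinane at the secondary hydroxyl to α-ketol F2, and F2 is reduced with Zn(BH4)2. The zinc alkoxide of the tertiary C4 hydroxyl chelates the C5 carbonyl and hydride enters from the peripheral, methyl-bearing face, which gives the cis-diol; the route is rejoined at 31. Only an error at C5 is repaired this way, not one at C4.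

**Step 28.** The most likely failure is enolisation of the C7 ketone toward C6, which would open the β,γ-epoxide by elimination or epimerise C6. The hindered ketone may also be slow to give the tetrasubstituted alkene. The fallback replaces the carbonyl olefination by ring-closing metathesis and uses no base. It sets out from 35: methylenation with Cp2TiMe2 (toluene, 70 °C) gives 7-methylidene compound F3, DDQ frees the C6 alcohol F4, and esterification (DCC, DMAP) with 2-{[(4-methoxyphenyl)methoxy]methyl}prop-2-enoic acid F5 (from 13, aqueous formaldehyde and K2CO3) gives acrylate F6. Ring-closing metathesis with the second-generation Grubbs catalyst in hot toluene closes the butenolide, and the route is rejoined at 38.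

**Step 23.** The most likely failure is slow displacement: the hindered tertiary alkoxide must reach the anti-periplanar conformer in a crowded ten-membered ring, and elimination of the mesylate toward C6 or methanolysis can compete. The fallback changes the way the C5 leaving group is made and displaced. It sets out from diol 31, skips mesylate 32, and uses Martin sulfurane (Ph2S[OC(CF3)2Ph]2, CH2Cl2, rt) to convert the secondary hydroxyl into an alkoxysulfonium group that the neighbouring tertiary hydroxyl displaces under neutral conditions, with the same inversion at C5. It rejoins the route at 33 and makes no new compound (F0).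

**Step 11.** The most likely failure is incomplete alkylation of the already substituted, more hindered aza-enolate 19 by the branched allylic bromide, with proton transfer or SN2′ attack eroding yield and trans selectivity. The fallback reverses the order of the two C–C bond formations. It sets out from 16: the unhindered aza-enolate 17 is alkylated first with bromide 10 to give the (4S)-monoalkylated hydrazone F7, and F7 is then deprotonated (t-BuLi) and alkylated with the small, very reactive chloromethyl ether 4. The route is rejoined at 20.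

## Further compounds

F1 | step 21 | (4R,5R,6S,7S,8S)-8-(tert-butyldimethylsilyloxy)-6-(4-methoxybenzyloxy)-7-(triethylsilyloxy)-14-(triisopropylsilyloxy)-11,12,13-trinorgermacr-1(10)E-ene-4,5-diol (C5 epimer of 31) | C[C@@]1(O)CC/C=C(CO[Si](C(C)C)(C(C)C)C(C)C)\C[C@H](O[Si](C)(C)C(C)(C)C)[C@@H](O[Si](CC)(CC)CC)[C@@H](OCc2ccc(OC)cc2)[C@H]1O
F2 | step 21 | (4R,6R,7S,8S)-8-(tert-butyldimethylsilyloxy)-4-hydroxy-6-(4-methoxybenzyloxy)-7-(triethylsilyloxy)-14-(triisopropylsilyloxy)-11,12,13-trinorgermacr-1(10)E-en-5-one | C[C@@]1(O)CC/C=C(CO[Si](C(C)C)(C(C)C)C(C)C)\C[C@H](O[Si](C)(C)C(C)(C)C)[C@@H](O[Si](CC)(CC)CC)[C@@H](OCc2ccc(OC)cc2)C1=O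
F3 | step 28 | (4R,5R,6R,8S)-8-(tert-butyldimethylsilyloxy)-4,5-epoxy-6-(4-methoxybenzyloxy)-7-methylidene-14-(triisopropylsilyloxy)-11,12,13-trinorgermacr-1(10)E-ene | C[C@@]12CC/C=C(CO[Si](C(C)C)(C(C)C)C(C)C)\C[C@H](O[Si](C)(C)C(C)(C)C)C(=C)[C@@H](OCc3ccc(OC)cc3)[C@H]1O2
F4 | step 28 | (4R,5R,6R,8S)-8-(tert-butyldimethylsilyloxy)-4,5-epoxy-7-methylidene-14-(triisopropylsilyloxy)-11,12,13-trinorgermacr-1(10)E-en-6-ol | C[C@@]12CC/C=C(CO[Si](C(C)C)(C(C)C)C(C)C)\C[C@H](O[Si](C)(C)C(C)(C)C)C(=C)[C@@H](O)[C@H]1O2
F5 | step 28 | 2-{[(4-methoxyphenyl)methoxy]methyl}prop-2-enoic acid | C=C(COCc1ccc(OC)cc1)C(=O)O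
F6 | step 28 | (4R,5R,6R,8S)-8-(tert-butyldimethylsilyloxy)-4,5-epoxy-7-methylidene-14-(triisopropylsilyloxy)-11,12,13-trinorgermacr-1(10)E-en-6-yl 2-{[(4-methoxyphenyl)methoxy]methyl}prop-2-enoate | C[C@@]12CC/C=C(CO[Si](C(C)C)(C(C)C)C(C)C)\C[C@H](O[Si](C)(C)C(C)(C)C)C(=C)[C@@H](OC(=O)C(=C)COCc3ccc(OC)cc3)[C@H]1O2
F0 | step 23 | none | none
F7 | step 11 | (2S)-N-[(4S)-2,2-dimethyl-4-[(2E)-2-({[tri(propan-2-yl)silyl]oxy}methyl)hepta-2,6-dien-1-yl]-1,3-dioxan-5-ylidene]-2-(methoxymethyl)pyrrolidin-1-amine | COC[C@@H]1CCCN1N=C1COC(C)(C)O[C@H]1C/C(CO[Si](C(C)C)(C(C)C)C(C)C)=C\CCC=C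
A1 | alternative 1 | fully acylated ten-membered ring with C14 tert-butyldimethylsilyl ether | CC(=O)OCC1=C2[C@@H](OC(=O)CC(C)C)C/C(CO[Si](C)(C)C(C)(C)C)=C\CC[C@@]3(C)O[C@@H]3[C@@H]2OC1=O
A2 | alternative 1 | open-chain C1 vinyl iodide with N-hydroxyphthalimide ester one carbon beyond C2 | CC(=O)OCC1=C([C@@H](OC(=O)CC(C)C)C/C(CO[Si](C)(C)C(C)(C)C)=C\I)[C@H]([C@H]2O[C@]2(C)CCC(=O)ON2C(=O)c3ccccc3C2=O)OC1=O
A3 | alternative 2 | ten-membered (4E)-alkene C1(10) enol triflate | COC1(OC)[C@@H](O[Si](C)(C)C(C)(C)C)C/C(OS(=O)(=O)C(F)(F)F)=C\CC/C(C)=C/[C@@H]1OCc1ccc(OC)cc1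
A4 | alternative 2 | cis-1-ethenyl-2-(prop-1-en-2-yl)cyclohexanol with C7 dimethyl ketal (C6 PMB ether and C8 silyl ether) | C=C[C@@]1(O)C[C@H](O[Si](C)(C)C(C)(C)C)C(OC)(OC)[C@@H](OCc2ccc(OC)cc2)[C@H]1C(C)=C
A5 | alternative 3 | ten-membered cycloalkynol with C7 alkenyl side chain | C=C(COCc1ccc(OC)cc1)[C@H]1[C@@H](O[Si](C)(C)C(C)(C)C)C/C(CO[Si](C)(C)C(C)(C)C)=C\CCC#C[C@@H]1O
A6 | alternative 3 | thirteen-membered propargyl allyl ether | O1CC#CCC/C=C(CO[Si](C)(C)C(C)(C)C)\C[C@H](O[Si](C)(C)C(C)(C)C)/C=C(COCc2ccc(OC)cc2)/C1
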